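## Retrosynthetic overview

1. (2S)-Flavanone 8 ⇐ racemic flavanone 7: the 2R enantiomer is removed by a catalyst-controlled kinetic resolution (asymmetric transfer hydrogenation of its ketone).
2. Ring C of 7 ⇐ 2'-hydroxychalcone 6 by intramolecular oxa-Michael addition (O1–C2 bond). It is the only ring made; rings A and B come with the starting materials.
3. Chalcone 6 ⇐ ring A methyl ketone 3 + 3,4,5-trimethoxybenzaldehyde 4 by intermolecular Claisen–Schmidt aldol condensation (C2–C3 bond, the bond that joins the two fragments).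
4. Ketone 3 ⇐ 3,4,5-trimethoxyphenol 1 by ortho C-acetylation.

Assumption: the SMILES is read as (2S)-5,6,7-trimethoxy-2-(3,4,5-trimethoxyphenyl)chroman-4-one (at C2: O1 > aryl > C3 > H); 1 and 4 are bought.

Abbreviations: Cp* = pentamethylcyclopentadienyl; TsDPEN = N-(p-toluenesulfonyl)-1,2-diphenylethane-1,2-diamine (bound as its monoanion); DMF-DMA = N,N-dimethylformamide dimethyl acetal; MOM = methoxymethyl; t-BuPyOx = 4-tert-butyl-2-(pyridin-2-yl)-4,5-dihydrooxazole.

## Route

Step 1
Reactants: 1 3,4,5-trimethoxyphenol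
Product: 3 1-(6-hydroxy-2,3,4-trimethoxyphenyl)ethan-1-one, via difluoroboron chelate 2 (not isolated)
Conditions: AcOH, BF3·OEt2 (3 equiv), 90 °C, 2.5 h; then H2O, 50 °C, 30 min
Reagents that add atoms: acetic acid, CC(=O)O
Why: BF3-promoted Friedel–Crafts C-acylation can only go ortho to the free hydroxyl (the two ortho positions are equivalent and the para position is blocked), and the ketone is held as its O,O-difluoroboron chelate 2 until water hydrolyses it to 3.

Step 2
Reactants: 3 1-(6-hydroxy-2,3,4-trimethoxyphenyl)ethan-1-one; 4 3,4,5-trimethoxybenzaldehyde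
Product: 6 (E)-1-(6-hydroxy-2,3,4-trimethoxyphenyl)-3-(3,4,5-trimethoxyphenyl)prop-2-en-1-one, via aldol adduct 5 (not isolated)
Conditions: KOH (50% aq, 10 equiv), EtOH, rt, 36 h; then 2 M HCl, 0 °C
Reagents that add atoms: none
Why: Claisen–Schmidt crossed aldol condensation, in which the non-enolisable aldehyde 4 takes the enolate of methyl ketone 3 to adduct 5 and E1cB dehydration to the conjugated (E)-enone drives the reaction, so this step forms the C–C bond joining the ring A and ring B fragments (the carbinol centre of 5 is lost again and needs no control).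

Step 3
Reactants: 6 (E)-1-(6-hydroxy-2,3,4-trimethoxyphenyl)-3-(3,4,5-trimethoxyphenyl)prop-2-en-1-one
Product: 7 racemic 5,6,7-trimethoxy-2-(3,4,5-trimethoxyphenyl)-2,3-dihydro-4H-chromen-4-one
Conditions: NaOAc (5 equiv), EtOH, reflux, 24 h
Reagents that add atoms: none
Why: Base-catalysed intramolecular oxa-Michael addition (6-endo-trig) of the phenoxide to the enone closes ring C, and the 6'-methoxy group, which twists the chalcone carbonyl out of conjugation, puts the chalcone–flavanone equilibrium on the flavanone side; C2 is formed racemic here and is resolved in step 4.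

Step 4
Reactants: 7 racemic 5,6,7-trimethoxy-2-(3,4,5-trimethoxyphenyl)-2,3-dihydro-4H-chromen-4-one
Product: 8 (2S)-5,6,7-trimethoxy-2-(3,4,5-trimethoxyphenyl)-2,3-dihydro-4H-chromen-4-one
Conditions: Cp*RhCl[(R,R)-TsDPEN] (1 mol%), HCO2H/Et3N (5:2), EtOAc, 30 °C, stopped at 53–55% conversion (chiral HPLC); SiO2, then recrystallisation from EtOH
Reagents that add atoms: none
Why: Noyori–Ikariya asymmetric transfer hydrogenation run as a kinetic resolution: the (R,R)-catalyst makes (4R)-benzylic alcohols and ring C takes hydride trans to the 2-aryl group (cis-alcohol), two demands met together only by the (2R)-ketone, so that enantiomer is reduced to the more polar (2R,4R)-cis-flavan-4-ol while the (2S)-ketone 8 is left, reaching ≥98% ee once conversion passes 50%, with its C2 centre untouched.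

## Compound list

1 | 3,4,5-trimethoxyphenol | COc1cc(O)cc(OC)c1OC | starting material
2 | difluoroboron chelate of 3 (2,2-difluoro-5,6,7-trimethoxy-4-methyl-1,3,2-benzodioxaborinine, zwitterionic O→B form; not isolated) | CC1=[O+][B-](F)(F)Oc2cc(OC)c(OC)c(OC)c12 | intermediate
3 | 1-(6-hydroxy-2,3,4-trimethoxyphenyl)ethan-1-one | CC(=O)c1c(O)cc(OC)c(OC)c1OC | intermediate
4 | 3,4,5-trimethoxybenzaldehyde | COc1cc(C=O)cc(OC)c1OC | starting material
5 | racemic 3-hydroxy-1-(6-hydroxy-2,3,4-trimethoxyphenyl)-3-(3,4,5-trimethoxyphenyl)propan-1-one (aldol adduct; not isolated) | COc1cc(C(O)CC(=O)c2c(O)cc(OC)c(OC)c2OC)cc(OC)c1OC | intermediate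
6 | (E)-1-(6-hydroxy-2,3,4-trimethoxyphenyl)-3-(3,4,5-trimethoxyphenyl)prop-2-en-1-one | COc1cc(/C=C/C(=O)c2c(O)cc(OC)c(OC)c2OC)cc(OC)c1OC | intermediate
7 | racemic 5,6,7-trimethoxy-2-(3,4,5-trimethoxyphenyl)-2,3-dihydro-4H-chromen-4-one | COc1cc(C2CC(=O)c3c(cc(OC)c(OC)c3OC)O2)cc(OC)c1OC | intermediate
8 | (2S)-5,6,7-trimethoxy-2-(3,4,5-trimethoxyphenyl)-2,3-dihydro-4H-chromen-4-one | COc1cc([C@@H]2CC(=O)c3c(cc(OC)c(OC)c3OC)O2)cc(OC)c1OC | target

## Step count and risks

Total step count: 4. Longest linear sequence: 4 steps (1 → 3 → 6 → 7 → 8); aldehyde 4 is bought.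

The three steps most likely to fail:

**Step 4.** The carbonyl group of 7 is electron-rich and flanked by the 5-methoxy group, so the transfer hydrogenation may be slow or too unselective to leave 8 at high ee. The fallback sets the stereocentre by asymmetric conjugate arylation instead of resolution, and sets out from 3. Heating 3 with DMF-DMA (CN(C)C(OC)OC, toluene, 100 °C) gives the enaminone (E)-3-(dimethylamino)-1-(6-hydroxy-2,3,4-trimethoxyphenyl)prop-2-en-1-one F1. Conc. HCl in CH2Cl2 at rt closes it, with loss of dimethylamine, to 5,6,7-trimethoxy-4H-chromen-4-one F2. Pd(OCOCF3)2 (5 mol%), (R)-t-BuPyOx (6 mol%), NH4PF6, H2O, ClCH2CH2Cl, 60 °C then adds 3,4,5-trimethoxyphenylboronic acid (COc1cc(B(O)O)cc(OC)c1OC) to the Re face of C2, and the fallback comes back to the route at 8. The (R)-ligand is chosen because the (S)-ligand is expected, by analogy with its cyclohexenone additions, to give the 2R series; this sense must be confirmed on the first run by chiral HPLC against racemate 7 and by the CD spectrum.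

**Step 2.** Ketone 3 reacts as its phenoxide, which slows enolisation of the hindered, doubly ortho-oxygenated acetyl group, and Cannizzaro loss of 4 can compete. The fallback masks the phenol and sets out from 3. NaH and MOMCl (COCCl) in DMF, 0 °C to rt, give 1-[2,3,4-trimethoxy-6-(methoxymethoxy)phenyl]ethan-1-one F3. Its simple monoanionic enolate condenses with 4 (KOH, EtOH, rt) to (E)-1-[2,3,4-trimethoxy-6-(methoxymethoxy)phenyl]-3-(3,4,5-trimethoxyphenyl)prop-2-en-1-one F4. 3 M HCl in MeOH at 50 °C removes the acetal, and the fallback comes back to the route at 6 (any 7 already formed is carried into step 3).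

**Step 1.** Hot BF3 can cleave the methyl ether next to the new carbonyl group, or the reaction can stall at the chelate. The fallback is a Houben–Hoesch acylation under milder Lewis acid conditions and sets out from 1. MeCN, ZnCl2 and dry HCl in Et2O at 0 °C precipitate 1-(6-hydroxy-2,3,4-trimethoxyphenyl)ethan-1-iminium chloride F5. This is filtered off and hydrolysed (H2O, 90 °C, 1 h), and the fallback comes back to the route at 3.

## Further compounds

F1 | step 4 | (E)-3-(dimethylamino)-1-(6-hydroxy-2,3,4-trimethoxyphenyl)prop-2-en-1-one | CN(C)/C=C/C(=O)c1c(O)cc(OC)c(OC)c1OC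
F2 | step 4 | 5,6,7-trimethoxy-4H-chromen-4-one | COc1cc2occc(=O)c2c(OC)c1OC
F3 | step 2 | 1-[2,3,4-trimethoxy-6-(methoxymethoxy)phenyl]ethan-1-one | COCOc1cc(OC)c(OC)c(OC)c1C(C)=O
F4 | step 2 | (E)-1-[2,3,4-trimethoxy-6-(methoxymethoxy)phenyl]-3-(3,4,5-trimethoxyphenyl)prop-2-en-1-one | COCOc1cc(OC)c(OC)c(OC)c1C(=O)/C=C/c1cc(OC)c(OC)c(OC)c1
F5 | step 1 | 1-(6-hydroxy-2,3,4-trimethoxyphenyl)ethan-1-iminium chloride | CC(=[NH2+])c1c(O)cc(OC)c(OC)c1OC.[Cl-]
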